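**Retrosynthetic overview**
1. Removing the benzyl ether and the acetonide, undoing the anti opening of a 7,8-epoxide by water at C8, and undoing an epoxidation anti to the acetonide leads back to the 5,6-cis-diol acetonide of a 5,6-dihydrochromone that still holds a C7=C8 double bond.
2. The key disconnection cuts C4a–C5 and C6–C7: an inverse-electron-demand Diels–Alder reaction with loss of CO2. The dienophile is 2,2-dimethyl-1,3-dioxole, which supplies C5–C6 with both oxygens held cis by its ring. The diene is a flat, achiral 4H,5H-pyrano[4,3-b]pyran-4,5-dione, where the diene C4a=C8a–C8=C7 of the later carbocycle is stored as a 2-pyrone (a C(=O)–O bridge from C4a to C7).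
3. Enabling feature: C4a carries the C4 ketone of the 4-pyranone ring and, in the precursor, also the lactone carbonyl. These two parallel C=O groups form a 1,3-dicarbonyl pocket that binds a chiral copper Lewis acid, and the C4a=C8a bond shared by both rings lets the 4-pyranone return as soon as CO2 leaves.
4. The precursor comes from an acylketene and 4-hydroxy-2-pyrone. The acylketene comes from a 6-(2-arylethyl)dioxinone, made by γ-alkylation of 2,2,6-trimethyl-1,3-dioxin-4-one with the benzylic bromide.
5. Ring order: 2-pyrone (bought), then 4-pyranone (step 3), then the carbocycle in place of the 2-pyrone (step 6).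

Key step: step 6

Remark on numbering: positions are numbered as in the target chromone (O1, C2, C3, C4, C4a, C5 to C8, C8a), also in the precursors. (R,R)-tBu-box is 2,2'-(propane-2,2-diyl)bis[(4R)-4-tert-butyl-4,5-dihydro-1,3-oxazole].
Assumption: 4-hydroxy-2H-pyran-2-one is taken as a catalogue compound, and the sense of induction in step 6 is assigned from the square-planar chelate model (both antipodes of the ligand are sold).

**Step 1**
Reactants: 1 3-(benzyloxy)-4-methoxybenzyl alcohol
Product: 2 3-(benzyloxy)-4-methoxybenzyl bromide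
Conditions: PBr3 (0.4 equiv), Et2O, 0 °C; used without storage
Reagents that add atoms: phosphorus tribromide, BrP(Br)Br
Why: Bromination of a benzylic alcohol through its phosphite ester (SN2 by bromide), under which both aryl ethers are inert.

**Step 2**
Reactants: 3 2,2,6-trimethyl-4H-1,3-dioxin-4-one; 2 3-(benzyloxy)-4-methoxybenzyl bromide
Product: 5 6-{2-[3-(benzyloxy)-4-methoxyphenyl]ethyl}-2,2-dimethyl-4H-1,3-dioxin-4-one, via lithium dienolate 4 (not isolated)
Conditions: LDA (1.1 equiv), THF/DMPU, −78 °C; then 2, −78 to −20 °C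
Reagents that add atoms: none
Why: Vinylogous (γ-selective) alkylation of the cross-conjugated lithium dienolate of the dioxinone with a reactive benzylic bromide, a known route to 6-(2-arylethyl)dioxinones, with DMPU favouring reaction at the γ-carbon.

**Step 3**
Reactants: 5 6-{2-[3-(benzyloxy)-4-methoxyphenyl]ethyl}-2,2-dimethyl-4H-1,3-dioxin-4-one; 6 4-hydroxy-2H-pyran-2-one
Product: 9 2-{2-[3-(benzyloxy)-4-methoxyphenyl]ethyl}-4H,5H-pyrano[4,3-b]pyran-4,5-dione, via acylketene 7 (not isolated), via C-acyl pyrone 8 (not isolated)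
Conditions: PhMe, 110 °C (acetone swept out); then TsOH·H2O (10 mol %), Dean–Stark
Reagents that add atoms: none
Why: Thermal retro-[4+2] of the dioxinone frees the acylketene, which acylates the nucleophilic C3 of the cyclic 1,3-dicarbonyl enol 6 (O-acylation is reversible at this temperature), and acid-catalysed cyclodehydration then closes the 4-pyranone, the reaction type by which diketene or dioxinones turn 4-hydroxycoumarins and 4-hydroxy-2-pyrones into fused 4-pyranones.

**Step 4**
Reactants: 10 racemic 2,2-dimethyl-1,3-dioxolane-4-carboxylic acid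
Product: 11 racemic 2,2-dimethyl-1,3-dioxolan-4-yl acetate
Conditions: Pb(OAc)4 (1.1 equiv), pyridine (0.2 equiv), EtOAc, rt to 40 °C
Reagents that add atoms: lead tetraacetate, CC(=O)O[Pb](OC(C)=O)(OC(C)=O)OC(C)=O
Why: Oxidative decarboxylation of an α-alkoxy acid with lead tetraacetate, in which the α-oxy radical is oxidised to the oxocarbenium ion and trapped by acetate as known for 1,3-dioxolane-4-carboxylic acids, and whose stereocentre does not matter because step 5 removes it.

**Step 5**
Reactants: 11 racemic 2,2-dimethyl-1,3-dioxolan-4-yl acetate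
Product: 12 2,2-dimethyl-1,3-dioxole
Conditions: flow pyrolysis, quartz tube, 450 °C, N2 stream; condensate distilled from K2CO3
Reagents that add atoms: none
Why: Ester pyrolysis (thermal syn elimination) of an α-acyloxy ether, the reaction type that turns 2-acetoxy-1,4-dioxane into 1,4-dioxene, and only the ring CH2 offers β-hydrogens, so only one alkene can form.

**Step 6**
Reactants: 9 2-{2-[3-(benzyloxy)-4-methoxyphenyl]ethyl}-4H,5H-pyrano[4,3-b]pyran-4,5-dione; 12 2,2-dimethyl-1,3-dioxole (3 equiv)
Product: 14 (5S,6R)-2-{2-[3-(benzyloxy)-4-methoxyphenyl]ethyl}-5,6-(isopropylidenedioxy)-5,6-dihydro-4H-chromen-4-one, via bridged lactone 13 (not isolated)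
Conditions: Cu(OTf)2 (10 mol %), (R,R)-tBu-box (11 mol %), 4 Å MS, CH2Cl2, −40 to 0 °C; then 2,2'-bipyridine (20 mol %), PhMe, 80 °C
Reagents that add atoms: none
Why: The C4 ketone and the lactone carbonyl, both on C4a and held parallel by the fused rings, chelate the divalent copper of the bis(oxazoline) complex and lower the LUMO of the 2-pyrone diene C4a=C8a–C8=C7, so that the electron-rich dioxole adds across C7 and C4a in an asynchronous inverse-electron-demand Diels–Alder reaction (C6–C7 leading, C4a–C5 following), after which the copper is tied up by bipyridine and warming expels the C(=O)–O bridge of 13 as CO2 by retro-[4+2] and restores the 4-pyranone. The closest known reaction type is the chiral-Lewis-acid-catalysed inverse-electron-demand Diels–Alder reaction of 3-carbonyl-substituted 2-pyrones with enol ethers, followed by thermal loss of CO2 to a cyclohexadiene. The carbocycle is closed by an intermolecular [4+2] cycloaddition that is suprafacial on both partners, first as a 2-oxabicyclo[2.2.2]octene and then, after cycloreversion, as the cyclohexadiene. C5 and C6 are held cis by the five-membered ring of the dioxole, and their absolute configuration follows from attack on the diene face left open by the tert-butyl group next to the lactone carbonyl combined with the endo approach (dioxole oxygens under C8a=C8), while C4a and C7 of 13 are transient centres that vanish with CO2. The step needs periselectivity for the 2-pyrone diene, secured because C7 is the only unsubstituted, doubly vinylogous acceptor carbon and only this path ends in irreversible loss of CO2, and it needs no regioselectivity because 12 is symmetric. It needs both face and endo selectivity, because an exo approach to the same face would end in the antipode once CO2 is lost.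

**Step 7**
Reactants: 14 the (5S,6R) diene acetonide
Product: 15 (5S,6S,7R,8R)-2-{2-[3-(benzyloxy)-4-methoxyphenyl]ethyl}-7,8-epoxy-5,6-(isopropylidenedioxy)-5,6,7,8-tetrahydro-4H-chromen-4-one (epoxide anti to the acetonide)
Conditions: mCPBA (1.3 equiv), CH2Cl2, 0 °C to rt
Reagents that add atoms: mCPBA, O=C(OO)c1cccc(Cl)c1
Why: Prilezhaev epoxidation of C7=C8, the only alkene outside the 4-pyranone, from the face anti to the cis-fused acetonide as with acetonides of arene cis-dihydrodiols, so that both new C–O bonds lie anti to the C5 and C6 oxygens.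

**Step 8**
Reactants: 15 the (5S,6S,7R,8R) epoxide
Product: 16 (5S,6R,7S,8S)-2-{2-[3-(benzyloxy)-4-methoxyphenyl]ethyl}-7,8-dihydroxy-5,6-(isopropylidenedioxy)-5,6,7,8-tetrahydro-4H-chromen-4-one
Conditions: H2O/1,4-dioxane (1:1), NaOBz (10 mol %), 90 °C
Reagents that add atoms: water, O
Why: SN2 opening of the epoxide by water under benzoate catalysis at C8, which is allylic to C4a=C8a and remote from the acetonide whereas C7 is deactivated and shielded by the neighbouring C6–O bond, so that inversion at C8 and retention of the C7–O bond give the 7,8-trans diol with the C8 hydroxyl syn to the acetonide.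

**Step 9**
Reactants: 16 the benzyl-protected 7,8-diol
Product: 17 (5S,6R,7S,8S)-7,8-dihydroxy-2-[2-(3-hydroxy-4-methoxyphenyl)ethyl]-5,6-(isopropylidenedioxy)-5,6,7,8-tetrahydro-4H-chromen-4-one
Conditions: H2 (1 atm), Pd/C (10 wt %), EtOAc/EtOH, rt
Reagents that add atoms: none
Why: Hydrogenolysis of the aryl benzyl ether, under which the 4-pyranone and the C5 and C8 carbinol carbons on this electron-poor ring should not be reduced at one atmosphere and room temperature.

**Step 10**
Reactants: 17 the phenol acetonide
Product: 18 (5S,6S,7R,8S)-5,6,7,8-tetrahydroxy-2-[2-(3-hydroxy-4-methoxyphenyl)ethyl]-5,6,7,8-tetrahydro-4H-chromen-4-one (target)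
Conditions: AcOH/H2O (4:1), 45 °C
Reagents that add atoms: none
Why: Acid-catalysed hydrolysis of the cis-fused isopropylidene acetal, which breaks no C–O bond at a stereocentre, and the electron-poor 4-pyranone disfavours cation formation at C5 or C8, so all four centres are kept.

**Compound list**
1 | 3-(benzyloxy)-4-methoxybenzyl alcohol | COc1ccc(CO)cc1OCc1ccccc1 | starting material
2 | 3-(benzyloxy)-4-methoxybenzyl bromide | COc1ccc(CBr)cc1OCc1ccccc1 | intermediate
3 | 2,2,6-trimethyl-4H-1,3-dioxin-4-one | CC1=CC(=O)OC(C)(C)O1 | starting material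
4 | lithium 2,2-dimethyl-6-methylidene-6H-1,3-dioxin-4-olate (lithium dienolate of 3) | [Li+].[O-]C1=CC(=C)OC(C)(C)O1 | intermediate
5 | 6-{2-[3-(benzyloxy)-4-methoxyphenyl]ethyl}-2,2-dimethyl-4H-1,3-dioxin-4-one | COc1ccc(CCC2=CC(=O)OC(C)(C)O2)cc1OCc1ccccc1 | intermediate
6 | 4-hydroxy-2H-pyran-2-one | OC1=CC(=O)OC=C1 | starting material
7 | 5-[3-(benzyloxy)-4-methoxyphenyl]pent-1-ene-1,3-dione (acylketene) | COc1ccc(CCC(=O)C=C=O)cc1OCc1ccccc1 | intermediate
8 | 3-{5-[3-(benzyloxy)-4-methoxyphenyl]-3-oxopentanoyl}-4-hydroxy-2H-pyran-2-one | COc1ccc(CCC(=O)CC(=O)C2=C(O)C=COC2=O)cc1OCc1ccccc1 | intermediate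
9 | 2-{2-[3-(benzyloxy)-4-methoxyphenyl]ethyl}-4H,5H-pyrano[4,3-b]pyran-4,5-dione | COc1ccc(CCC2=CC(=O)C3=C(O2)C=COC3=O)cc1OCc1ccccc1 | intermediate
10 | racemic 2,2-dimethyl-1,3-dioxolane-4-carboxylic acid | CC1(C)OCC(O1)C(=O)O | starting material
11 | racemic 2,2-dimethyl-1,3-dioxolan-4-yl acetate | CC(=O)OC1COC(C)(C)O1 | intermediate
12 | 2,2-dimethyl-1,3-dioxole | CC1(C)OC=CO1 | intermediate
13 | (4aS,5S,6R,7S) endo bridged lactone: C(=O)–O bridge from C4a to C7, dioxolane oxygens at C5 and C6 syn to the C8a=C8 bridge and anti to the lactone bridge | O=C1C=C(CCc5ccc(OC)c(OCc6ccccc6)c5)OC2=C[C@@H]3OC(=O)[C@]12[C@@H]4OC(C)(C)O[C@@H]43 | intermediate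
14 | (5S,6R)-2-{2-[3-(benzyloxy)-4-methoxyphenyl]ethyl}-5,6-(isopropylidenedioxy)-5,6-dihydro-4H-chromen-4-one | COc1ccc(CCc2cc(=O)c3c(o2)C=C[C@H]2OC(C)(C)O[C@@H]32)cc1OCc1ccccc1 | intermediate
15 | (5S,6S,7R,8R)-7,8-epoxide of 14, anti to the acetonide | COc1ccc(CCc2cc(=O)c3c(o2)[C@@H]4O[C@@H]4[C@H]2OC(C)(C)O[C@@H]32)cc1OCc1ccccc1 | intermediate
16 | (5S,6R,7S,8S)-7,8-diol 5,6-acetonide, benzyl ether | COc1ccc(CCc2cc(=O)c3c(o2)[C@@H](O)[C@H](O)[C@H]2OC(C)(C)O[C@@H]32)cc1OCc1ccccc1 | intermediate
17 | (5S,6R,7S,8S)-7,8-diol 5,6-acetonide, free phenol | COc1ccc(CCc2cc(=O)c3c(o2)[C@@H](O)[C@H](O)[C@H]2OC(C)(C)O[C@@H]32)cc1O | intermediate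
18 | (5S,6S,7R,8S)-5,6,7,8-tetrahydroxy-2-[2-(3-hydroxy-4-methoxyphenyl)ethyl]-5,6,7,8-tetrahydro-4H-chromen-4-one | COc1ccc(CCc2cc(=O)c3c(o2)[C@@H](O)[C@H](O)[C@@H](O)[C@H]3O)cc1O | target

**Step count and risks**
Total step count: 10. Longest linear sequence: 8 (steps 1, 2, 3, 6, 7, 8, 9, 10).

Steps most likely to fail:

1. **Step 6.**
   - Risk: the donor-substituted pyrone may add slowly. The Lewis acid may oligomerise the dioxole before cycloaddition. Reaction through the exo approach or on the shielded face would lower the enantiopurity.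
   - Fallback, from 9 and 12 back to 14: the two are heated without catalyst (PhMe, sealed tube, 110 °C). Cycloaddition and loss of CO2 then run thermally through 13 and the antipode of the bridged lactone F1. They should give the racemate made of 14 and the antipode of the diene acetonide F2.
   - Preparative chromatography on a chiral stationary phase separates the two, so absolute control moves from a catalyst to a separation.

2. **Step 3.**
   - Risk: O-acylation of the 4-hydroxyl group followed by closure in the Pechmann sense, or dimerisation of the acylketene, may take the place of C-acylation at C3.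
   - Fallback, from 5 back to 9, with the order of ring formation reversed: 5 is heated with ethyl 3-(pyrrolidin-1-yl)but-2-enoate (PhMe, 110 °C). The acylketene 7 acylates the enamine carbon and closes with loss of the amine to ethyl 6-{2-[3-(benzyloxy)-4-methoxyphenyl]ethyl}-2-methyl-4-oxo-4H-pyran-3-carboxylate F3.
   - Me2NCH(OMe)2 (110 °C) condenses with the doubly activated 2-methyl group to give the 2-[(E)-2-(dimethylamino)vinyl]pyranone ester F4. Aqueous HCl in AcOH (80 °C) hydrolyses the enamine and lactonises the enol onto the ester, as in isocoumarin syntheses.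

3. **Step 8.**
   - Risk: water may attack at C7 in competition, or the epoxide may isomerise on heating.
   - Fallback, from 14 back to 16, bypassing 15: Upjohn dihydroxylation (OsO4 cat., NMO, acetone/H2O) anti to the acetonide gives the (5S,6R,7S,8R) 7,8-cis diol F5.
   - A Mitsunobu reaction (4-nitrobenzoic acid, PPh3, DIAD, THF) at the more reactive allylic C8 hydroxyl inverts this centre to give the 8-(4-nitrobenzoate) F6. A cis diol cannot divert to an epoxide here. Methanolysis (K2CO3 cat., MeOH) then frees the diol.

**Further compounds**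
F1 | step 6 | antipode of bridged lactone 13 (4aR,5R,6S,7R) | O=C1C=C(CCc5ccc(OC)c(OCc6ccccc6)c5)OC2=C[C@H]3OC(=O)[C@@]12[C@H]4OC(C)(C)O[C@H]43
F2 | step 6 | antipode of diene acetonide 14 (5R,6S) | COc1ccc(CCc2cc(=O)c3c(o2)C=C[C@@H]2OC(C)(C)O[C@H]32)cc1OCc1ccccc1
F3 | step 3 | ethyl 6-{2-[3-(benzyloxy)-4-methoxyphenyl]ethyl}-2-methyl-4-oxo-4H-pyran-3-carboxylate | CCOC(=O)C1=C(C)OC(CCc2ccc(OC)c(OCc3ccccc3)c2)=CC1=O
F4 | step 3 | ethyl 6-{2-[3-(benzyloxy)-4-methoxyphenyl]ethyl}-2-[(E)-2-(dimethylamino)vinyl]-4-oxo-4H-pyran-3-carboxylate | CCOC(=O)C1=C(/C=C/N(C)C)OC(CCc2ccc(OC)c(OCc3ccccc3)c2)=CC1=O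
F5 | step 8 | (5S,6R,7S,8R)-7,8-cis diol 5,6-acetonide, benzyl ether | COc1ccc(CCc2cc(=O)c3c(o2)[C@H](O)[C@H](O)[C@H]2OC(C)(C)O[C@@H]32)cc1OCc1ccccc1
F6 | step 8 | (5S,6R,7R,8S)-7-hydroxy-8-(4-nitrobenzoyloxy) 5,6-acetonide, benzyl ether | COc1ccc(CCc2cc(=O)c3c(o2)[C@@H](OC(=O)c4ccc(cc4)[N+](=O)[O-])[C@H](O)[C@H]2OC(C)(C)O[C@@H]32)cc1OCc1ccccc1
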